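All constants were set for the occasion; no experiment stands behind them.

- red: substrate 0.76 M; temperature 60 °C; time 2.5 min
- grey: substrate 0.76 M; temperature 35 °C; time 2.5 min

    substrate → target (k1 = 0.0012 /min, Ea1 = 117 kJ/mol)
    substrate ⇌ dormant form (K2 = 0.33, k2 = 1.9 /min, Ea2 = 90.0 kJ/mol, ΔH2 = −39.0 kJ/mol)
    target → over-reaction product (k3 = 0.043 /min, Ea3 = 108 kJ/mol)
    substrate + target → 2 target (k4 = 0.71 /M/min, Ea4 = 77.0 kJ/mol)
    (constants at 60 °C)

- the best flask by share of target in all that became target or over-reaction product; "all alike" if 1.5 percentage points covers them all (red / grey / all alike)
- share of target in all that became target or over-reaction product, red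
- share of target in all that became target or over-reaction product, grey

- all constants are for 60 °C and move with temperature by the activation energies and enthalpies

Every target ever formed stands either as target or as over-reaction product, and over-reaction product grows at k[target], with k the over-reaction constant. So, from a start without over-reaction product, its amount is k times the time integral of [target], and with τ as that integral over [target] now:

[over-reaction product]/[target] = kτ, share = 1/(1 + kτ)

In red, k is 0.043 /min. In red, substrate and dormant form relax with a half-life of 0.0905 min, shorter than the 2.5 min run, so [substrate] is taken as 0.571 M. In red, step 4 is then pseudo-first-order in target, and target multiplies at a net rate λ = 0.363 /min.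

The slow end ignores this growth. Supply is steady, [target] rises in a straight line, and

τ = t/2 = 1.25 min, share 94.9%

The fast end takes pure growth:

τ = 1/λ = 2.76 min, share 89.4%

The two part, and the second cheats: its τ is longer than the run itself, and λt is 0.907, no large number. Solving steady supply plus growth from zero target joins the ends, and the supply cancels:

τ = 1/λ − t/(exp(λt) − 1) = 1.06 min

This τ is the standing time of target, the time integral of [target] divided by [target] now. It lies below the slow end, and it gives red 95.6%.

In grey, k falls to 0.001818 /min. With the whole charge counted as substrate, the estimate for grey puts λ at 0.0548 /min, so

τ = 1.22 min, share 99.8%

In this reckoning grey leads red by 4.2 percentage points, more than the margin, because k differs by a factor of 23.7 and τ by a factor of 1.15.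

The forecast gives 95.6% for red, 99.8% for grey and grey as best, holding that the dormant form "barely moves the share".

The simulation gives 95.6% for red and 99.8% for grey, with grey best. The reaction of substrate to dormant form counts for little in the red share. In the standing time of red, the whole charge as substrate makes λ 0.497 /min and moves τ from 1.06 min to 0.998 min, a reckoned shift of 0.26 points in the share.

A flask like red kept at 75 °C has k = 0.231 /min. Taking [substrate] as 0.644 M gives λ = 1.28 /min, τ = 0.674 min and a share of 86.5%. The computed share there is 85.8%.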